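**Plan**
1. The target is a 27-membered lactone whose ring holds one ester (C1 carbonyl, ring O) and 25 methylenes (C2–C26); there is no other functional group.
2. Ring cut: the unfunctionalised CH2–CH2 bond C7–C8, taken apart into a primary bromide at C7 and a B-alkyl borane at C8 that comes from a terminal alkene C8=C9.
3. Chain cuts: the ester bond C1–O (a 7-bromoheptanoyl unit plus a C19 alkenol) and the chain bond C15–C16 of that alkenol (a C8 Grignard reagent plus a C11 bromo alcohol).
4. Forward order: C15–C16 is joined first, then the ester C1–O, and the only ring arises last by hydroboration and intramolecular alkyl–alkyl coupling at C7–C8.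
5. Enabling feature: since C2–C25 are all CH2, the ring can be closed directly at the final oxidation level from a vinyl group and a primary bromide, both remote from the ester, and nothing has to be removed afterwards.
6. Stereochemistry: none to set; the target is achiral and has no double bond.

Key step: step 3

Remark: atoms are numbered as in the parent 26-hydroxyhexacosanoic acid (C1 = lactone carbonyl, C26 = OCH2).

**Step 1**
Reactants: 1 8-bromooct-1-ene; 2 11-bromoundecan-1-ol
Product: 5 nonadec-18-en-1-ol, via oct-7-en-1-ylmagnesium bromide 3 (not isolated), via bromomagnesium 11-bromoundecan-1-olate 4 (not isolated)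
Conditions: 1 (2.6 equiv), Mg, THF, rt to 45 °C; then 2 (1.0 equiv), Li2CuCl4 (3 mol %), THF, −10 °C to rt; aq NH4Cl
Reagents that add atoms: none
Why: Li2CuCl4-catalysed Grignard–alkyl bromide cross-coupling (Kochi coupling): one equivalent of 3 deprotonates 2 to alkoxide 4, and the organocuprate formed from 3 then substitutes its primary bromide, which joins C15 to C16 and leaves the remote terminal alkene untouched; no stereocenter arises.

**Step 2**
Reactants: 5 nonadec-18-en-1-ol; 6 7-bromoheptanoic acid
Product: 7 nonadec-18-en-1-yl 7-bromoheptanoate
Conditions: 6 (1.2 equiv), TsOH·H2O (5 mol %), toluene, reflux, Dean–Stark trap; aq NaHCO3 wash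
Reagents that add atoms: none
Why: Fischer esterification, in which azeotropic removal of water pulls the acid-catalysed equilibrium to the ester while the primary bromide and the isolated terminal alkene should stay inert to catalytic sulfonic acid; no stereocenter arises.

**Step 3**
Reactants: 7 nonadec-18-en-1-yl 7-bromoheptanoate
Product: 9 26-hexacosanolide, via B-alkyl-9-BBN bromo ester 8 (not isolated)
Conditions: 9-BBN (1.05 equiv), THF, 0 °C to rt, 6 h; then syringe-pump addition over 36 h to Pd(OAc)2 (25 mol %), PCy3 (50 mol %), K3PO4·H2O (3 equiv), THF, rt, 5 mM final concentration, then 12 h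
Reagents that add atoms: none
Why: Proposed new method: 9-BBN should add to the terminal alkene C8=C9 with boron on C8 (anti-Markovnikov hydroboration) without touching the ester or the bromide, and the hydroxide-activated borate then meets the C7–Br end at palladium through SN2-type oxidative addition of the primary bromide to zerovalent palladium bearing PCy3, intramolecular transmetalation of the primary alkyl group and reductive elimination, which forms the C7–C8 bond. The closest known reaction types are the intermolecular alkyl–alkyl Suzuki–Miyaura coupling of β-hydrogen-bearing primary alkyl bromides with B-alkyl-9-BBN reagents under Pd(OAc)2/PCy3/K3PO4·H2O at room temperature, which tolerates esters, and the macrocyclising B-alkyl Suzuki–Miyaura coupling of alkenyl halides; new is the sp3–sp3 ring closure. The only ring, the 27-membered lactone, closes end to end by reductive elimination from a 28-membered palladacycle, a macrocyclisation to which no exo or endo descriptor applies and which meets no strain beyond that of a large polymethylene ring. No stereocenter is formed. The step needs ring closure over intermolecular coupling and coupling over β-hydride elimination: the first should be secured by slow addition, which keeps free 8 at a few millimolar while the catalyst stays concentrated enough for the slow bimolecular oxidative addition, the second by the bulky electron-rich PCy3, under which primary alkylpalladium bromides persist at room temperature. Only the B–C8 bond should transmetalate, because the two secondary ring carbons of the 9-BBN cage transfer much more slowly.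

**Compound list**
1 | 8-bromooct-1-ene | C=CCCCCCCBr | starting material
2 | 11-bromoundecan-1-ol | OCCCCCCCCCCCBr | starting material
3 | oct-7-en-1-ylmagnesium bromide | C=CCCCCCC[Mg]Br | intermediate
4 | bromomagnesium 11-bromoundecan-1-olate | BrCCCCCCCCCCCO[Mg]Br | intermediate
5 | nonadec-18-en-1-ol | OCCCCCCCCCCCCCCCCCC=C | intermediate
6 | 7-bromoheptanoic acid | OC(=O)CCCCCCBr | starting material
7 | nonadec-18-en-1-yl 7-bromoheptanoate | BrCCCCCCC(=O)OCCCCCCCCCCCCCCCCCC=C | intermediate
8 | 19-(9-borabicyclo[3.3.1]nonan-9-yl)nonadecyl 7-bromoheptanoate | BrCCCCCCC(=O)OCCCCCCCCCCCCCCCCCCCB1C2CCCC1CCC2 | intermediate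
9 | 26-hexacosanolide (oxacycloheptacosan-2-one) | O=C1CCCCCCCCCCCCCCCCCCCCCCCCCO1 | target

Total step count: 3
Longest linear sequence: 3 steps (1 and 2 to 5, then 7, then 9)

**Steps most likely to fail**

Most at risk is step 3, the step that carries the label. The oxidative addition is slow and bimolecular, so under dilution unreacted borane can build up and couple between molecules to linear and cyclic oligomers. β-Hydride elimination at palladium and protodeboronation would also drain the two chain ends. The fallback uses known chemistry and closes the same C7–C8 bond as an alkene; it sets out from 2 and comes back at 9. Compound 2 is coupled under the conditions of step 1 with non-8-en-1-ylmagnesium bromide F1 (from 9-bromonon-1-ene and Mg) to give icos-19-en-1-ol F2. Fischer esterification with oct-7-enoic acid gives icos-19-en-1-yl oct-7-enoate F3. Ring-closing metathesis with second-generation Grubbs catalyst, (H2IMes)(PCy3)Cl2Ru=CHPh, in CH2Cl2 at reflux and 2 mM should give oxacycloheptacos-8-en-2-one F4 as an E/Z mixture. Hydrogenation over Pd/C in ethyl acetate then gives 9.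

Second is step 1. The bromomagnesium alkoxide 4 may aggregate or precipitate in cold THF and slow the copper-catalysed substitution, so that homocoupling and halogen–magnesium exchange of 3 take over. The fallback avoids organomagnesium chemistry and a free alkoxide; it sets out from 1 and comes back at 5. Undec-10-en-1-ol is silylated (TBSCl, imidazole, DMF) to tert-butyldimethyl(undec-10-en-1-yloxy)silane F5. Hydroboration with 9-BBN (1.0 equiv, THF) gives tert-butyl{[11-(9-borabicyclo[3.3.1]nonan-9-yl)undecyl]oxy}dimethylsilane F6. Intermolecular alkyl–alkyl Suzuki–Miyaura coupling of F6 with 1 (Pd(OAc)2, PCy3, K3PO4·H2O, THF, rt), which should tolerate the alkene of 1 once all 9-BBN is consumed, gives tert-butyldimethyl(nonadec-18-en-1-yloxy)silane F7. TBAF in THF then releases 5.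

Third is step 2. Hot sulfonic acid may move the terminal double bond into the chain, or the equilibrium may stop short of full conversion. The fallback activates the alcohol instead of the acid under neutral conditions; it sets out from 5 and comes back at 7. Mitsunobu esterification of 6 with 5 (PPh3, DIAD, THF, 0 °C to rt) should give 7 directly. It forms no compound outside the compound list (entry F0).

**Further compounds**
F1 | step 3 | non-8-en-1-ylmagnesium bromide | C=CCCCCCCC[Mg]Br
F2 | step 3 | icos-19-en-1-ol | OCCCCCCCCCCCCCCCCCCC=C
F3 | step 3 | icos-19-en-1-yl oct-7-enoate | C=CCCCCCC(=O)OCCCCCCCCCCCCCCCCCCC=C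
F4 | step 3 | oxacycloheptacos-8-en-2-one (E/Z mixture) | O=C1CCCCCC=CCCCCCCCCCCCCCCCCCCO1
F5 | step 1 | tert-butyldimethyl(undec-10-en-1-yloxy)silane | C=CCCCCCCCCCO[Si](C)(C)C(C)(C)C
F6 | step 1 | tert-butyl{[11-(9-borabicyclo[3.3.1]nonan-9-yl)undecyl]oxy}dimethylsilane | CC(C)(C)[Si](C)(C)OCCCCCCCCCCCB1C2CCCC1CCC2
F7 | step 1 | tert-butyldimethyl(nonadec-18-en-1-yloxy)silane | C=CCCCCCCCCCCCCCCCCCO[Si](C)(C)C(C)(C)C
F0 | step 2 | none | none
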